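The earlier runs and the new flask are calculated for substances that don't exist, noise included.

If two nucleophiles compete for one intermediate, I first ask how it divides between them, and then how much of each stands beside it while it forms.

| flask | starting material | first nucleophile | second nucleophile | protic impurity | temperature | remark | time |
|---|---|---|---|---|---|---|---|
| zeta | 0.050 M | 0.055 M | 0.065 M | 2.5 mM | 45 °C | run made earlier |  |
| delta | 0.050 M | 0.055 M | 0.044 M | 2.5 mM | 60 °C | run made earlier |  |
| theta | 0.050 M | 0.055 M | 0.098 M | 2.5 mM | 45 °C | run made earlier |  |
| alpha | 0.050 M | 0.11 M | 0.065 M | 2.5 mM | 60 °C | run made earlier |  |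
| violet | 0.050 M (fed, over 2.5 d) | 0.0550 M | 0.0650 M | 2.50 mM | 60 °C | all else is in the flask from the start; the feed brings no volume worth counting | 6.0 d |
| grey | 0.050 M (fed, over 2.5 d) | 0.0550 M | 0.0650 M | 2.50 mM |  | the addition at 40 °C, then warmed to 60 °C; the feed brings no volume worth counting | 6.0 d |
| red | 0.050 M | 0.0550 M | 0.0650 M (fed, over 2.5 d) | 2.50 mM | 60 °C | all else is in the flask from the start; the feed brings no volume worth counting | 6.0 d |
| green | 0.050 M (in portions, 2, over 2.5 d) | 0.0550 M | 0.0650 M | 2.50 mM | 60 °C | first portion at the start, last at 2.5 d | 6.0 d |

| run | time / d | target / % | other capture product / % |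
|---|---|---|---|
| zeta | 0.500 | 0 | 42 |
| zeta | 1.04 | 3 | 65 |
| zeta | 2.00 | 7 | 85 |
| zeta | 4.00 | 5 | 92 |
| zeta | 8.00 | 1 | 90 |
| delta | 0.417 | 13 | 77 |
| delta | 0.833 | 9 | 83 |
| delta | 1.25 | 11 | 81 |
| delta | 2.50 | 10 | 86 |
| delta | 5.00 | 11 | 82 |
| theta | 2.00 | 3 | 89 |
| theta | 4.00 | 7 | 94 |
| theta | 6.00 | 3 | 92 |
| theta | 8.00 | 0 | 95 |
| theta | 10.0 | 0 | 94 |
| alpha | 0.417 | 7 | 78 |
| alpha | 1.25 | 9 | 84 |
| alpha | 2.00 | 8 | 82 |
| alpha | 3.00 | 3 | 85 |
| alpha | 5.00 | 8 | 84 |

(standard deviation of a reading: 2 percentage points)

- the flask with the highest share of target in target plus other capture product ("all alike" if they lie within 1.5 percentage points) (violet / grey / red / green / all alike)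
- share of target in target plus other capture product at the end, violet
- share of target in target plus other capture product at the end, grey
- share of target in target plus other capture product at the end, red
- share of target in target plus other capture product at the end, green

- steps under discussion: starting material + protic impurity -> quenched substrate; intermediate -> solvolysis product; starting material -> intermediate; intermediate -> side product; second nucleophile + intermediate -> other capture product; first nucleophile + intermediate -> target; target <-> isomer of the product

How does the intermediate divide? Each nucleophile is consumed in proportion to what is left of it, so the logarithms of their remaining fractions keep a fixed ratio, the selectivity factor. The alpha run at 5.00 d shows target 8% and other capture product 84%, and counting target alone, as if none of it had turned into isomer of the product, these read as a factor of 0.0357, first nucleophile against second; any target turned into its isomer would raise that reading. So I define the break-even level, the fraction of its charge at which the second nucleophile captures as fast as a whole charge of the first: 3.02%.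

Does feeding the starting material move the second nucleophile towards that level? In violet and green it is present from the start, and even after capturing the whole charge 23.1% of it remains, more than the break-even level. I therefore reckon target, together with any isomer of the product, at about 5.60% of the charge in both. This counts the whole charge as captured by the second nucleophile, and it is a part of the charge, not the share that the forecast gives.

What happens when the second nucleophile is the one fed? By the first delta reading, at 0.417 d, products already stand at 90.0%, and that time is shorter than the addition. In that time red's feed delivers second nucleophile worth 21.7% of the starting material. If it is consumed as it arrives, other capture product stays near that figure, and the rest of the intermediate is open to the first nucleophile. So I expect red highest, by far.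

The forecast names red: violet 4.6%, grey 4.1%, red 68%, green 4.6%. Its ground for the flasks with fed starting material is that the share depends on the path of the two nucleophiles, “not on SM timing”.

The flasks give red as highest: violet 5.08%, grey 4.49%, red 65.2%, green 5.08%.

    starting material + protic impurity → quenched substrate (k = 5.30 M⁻¹ h⁻¹, Ea = 86.0 kJ mol⁻¹)
    intermediate → solvolysis product (k = 0.0700 h⁻¹, Ea = 122 kJ mol⁻¹)
    starting material → intermediate (k = 0.250 h⁻¹, Ea = 96.0 kJ mol⁻¹)
    intermediate → side product (k = 0.0750 h⁻¹, Ea = 97.0 kJ mol⁻¹)
    second nucleophile + intermediate → other capture product (k = 500 M⁻¹ h⁻¹, Ea = 48.0 kJ mol⁻¹)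
    first nucleophile + intermediate → target (k = 27.0 M⁻¹ h⁻¹, Ea = 66.0 kJ mol⁻¹)
    target ⇌ isomer of the product (K = 0.400, k = 0.0500 h⁻¹, Ea = 122 kJ mol⁻¹, ΔH = −71.0 kJ mol⁻¹)
    (constants at 60 °C)

Red has come to rest. The constants of the scheme put the break-even level at 4.57% at 60 °C, above my reading of 3.02%, which counted target without its isomer of the product. At 6.00 d red's starting material stands at 0% and its intermediate at 0%, while the second nucleophile left, 81% of its charge, is 17.7 times that level. At 60.0 d red's share reads 65.2%. Target and isomer of the product relax with a half-life of 0.165 d, shorter than the 6.0 d of the run. Grey holds 31%, 6.71 times that level, with intermediate at 0%, and its share at 60.0 d reads 4.49%.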